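**Retrosynthetic overview**

1. Prinsepiol 17 ⇐ tetrasilyl ether 16 (fluoride) ⇐ bis-lactol diacetate 11 + aryl nucleophile from 13: C2–Ar and C6–Ar are made last, by aryl addition to the two oxocarbenium ions on the convex face.
2. 11 ⇐ bis-γ-lactone 9/8/7 ⇐ bis(benzyloxymethyl) tartrate acetonide 5: the acyl C–O bonds O3–C2 and O7–C6 close both oxolane rings together by double lactonisation.
3. 5 ⇐ dimethyl L-tartrate acetonide 2 + 2 BOMCl 3: C1–C8 and C5–C4 by two successive enolate alkylations with retention.
4. Feature used: the chain C2–C1(OH)–C5(OH)–C6 (bridgehead carbinols C1/C5 shared by both oxolane rings of the 3,7-dioxabicyclo[3.3.0]octane, flanked by the ArCH carbons C2/C6) is the carbon chain of (2R,3R)-tartaric acid with each carbinol H replaced by a CH2O arm (C8 on C1, C4 on C5).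
5. Ring order: no ring in the key step; both oxolane rings in step 3 (as lactones); the temporary dioxolane is removed in step 4; aryl groups in step 9.

Key step: step 2

Remark: lactol 10 and diacetate 11 are carried as anomer mixtures (anomeric centres undefined in the SMILES), since all anomers ionise to the same oxocarbenium ions. The bridgehead descriptors change from R (7–11) to S (16, 17) only through a change in CIP rank of C2/C6; no bridgehead bond is touched after step 2.

**Route**

Step 1
Reactants: 1 L-(+)-tartaric acid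
Product: 2 dimethyl (4R,5R)-2,2-dimethyl-1,3-dioxolane-4,5-dicarboxylate
Conditions: Me2C(OMe)2, MeOH, TsOH·H2O (cat.), cyclohexane, reflux with removal of the acetone/MeOH azeotrope; K2CO3; distil
Reagents that add atoms: 2,2-dimethoxypropane, COC(C)(C)OC; methanol, CO
Why: Fischer esterification and acid-catalysed ketalisation of the trans-diol run in one pot and are driven by removal of the volatiles, and neither touches the two stereocentres.

Step 2
Reactants: 2 dimethyl (4R,5R)-2,2-dimethyl-1,3-dioxolane-4,5-dicarboxylate; 3 benzyl chloromethyl ether (2.6 equiv in two portions)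
Product: 5 dimethyl (4R,5R)-4,5-bis[(benzyloxy)methyl]-2,2-dimethyl-1,3-dioxolane-4,5-dicarboxylate, via mono(benzyloxymethyl) diester 4 (not isolated)
Conditions: LDA (1.1 equiv), THF–DMPU, −78 °C; 3 (1.1 equiv), −78 °C; then LDA (1.3 equiv), −78 °C; 3 (1.5 equiv), −78 → −50 °C; AcOH quench at −78 °C
Reagents that add atoms: none
Why: LDA removes the proton α to one ester to give a lithium ester enolate whose trigonal carbon stays in the dioxolane, and C-alkylation by the α-chloro ether (SN2 with strong oxocarbenium character) forms C1–C8; a second deprotonation at the only remaining α-CH and a second alkylation form C5–C4. The closest known reaction type is the α-alkylation of tartrate acetonide ester enolates, which proceeds with retention because the stereocentre lost on enolisation is rebuilt under control of its neighbour. No ring is closed in this step. The first quaternary centre is set by the adjacent CH(CO2Me) centre; the second is set by the new quaternary centre, the electrophile entering anti to its sp3 benzyloxymethyl arm and syn to its flat, smaller ester, so that the C2-symmetric trans-diester (4R,5R) should result with each CH2OBn cis to the distal ester. The step needs C-alkylation to outrun β-elimination (opening of the dioxolane) and N-alkylation of the base, which is secured by the ring C–O bond lying close to the nodal plane of the enolate, by working at or below −70 °C and by the very high reactivity of the chloromethyl ether in THF–DMPU; staged addition of base and electrophile keeps the two alkylations apart.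

Step 3
Reactants: 5 dimethyl (4R,5R)-4,5-bis[(benzyloxy)methyl]-2,2-dimethyl-1,3-dioxolane-4,5-dicarboxylate
Product: 7 (1R,5R)-1,5-(isopropylidenedioxy)-3,7-dioxabicyclo[3.3.0]octane-2,6-dione, via bis(hydroxymethyl) diester 6 (not isolated)
Conditions: H2 (1 atm), 10% Pd/C, MeOH, rt; filter; TsOH (cat.), toluene, 60 °C
Reagents that add atoms: none
Why: Hydrogenolysis of the two benzyl ethers frees two primary hydroxyls, each held cis to the distal ester across the dioxolane, and each closes a γ-lactone by 5-exo-trig acyl substitution (double lactonisation to the [3.3.3]propellane) without touching a stereocentre.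

Step 4
Reactants: 7 (1R,5R)-1,5-(isopropylidenedioxy)-3,7-dioxabicyclo[3.3.0]octane-2,6-dione
Product: 8 (1R,5R)-1,5-dihydroxy-3,7-dioxabicyclo[3.3.0]octane-2,6-dione
Conditions: TFA–H2O (9:1), rt → 40 °C; evaporate, azeotrope with toluene
Reagents that add atoms: none
Why: Acid hydrolysis of the isopropylidene ketal is helped by relief of propellane strain, while the γ-lactones persist in acid and any opened hydroxy acid relactonises on concentration.

Step 5
Reactants: 8 (1R,5R)-1,5-dihydroxy-3,7-dioxabicyclo[3.3.0]octane-2,6-dione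
Product: 9 (1R,5R)-1,5-bis(triethylsilyloxy)-3,7-dioxabicyclo[3.3.0]octane-2,6-dione
Conditions: TESOTf (3 equiv), 2,6-lutidine (5 equiv), CH2Cl2, 0 °C → rt
Reagents that add atoms: triethylsilyl trifluoromethanesulfonate, CC[Si](CC)(CC)OS(=O)(=O)C(F)(F)F
Why: Silyl triflate with a hindered pyridine base silylates even tertiary alcohols, and the TES ethers are non-participating in the later oxocarbenium chemistry and removable with fluoride.

Step 6
Reactants: 9 (1R,5R)-1,5-bis(triethylsilyloxy)-3,7-dioxabicyclo[3.3.0]octane-2,6-dione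
Product: 10 (1R,5R)-1,5-bis(triethylsilyloxy)-3,7-dioxabicyclo[3.3.0]octane-2,6-diol (anomer mixture)
Conditions: DIBAL-H (2.3 equiv), CH2Cl2, −78 °C; MeOH at −78 °C; aq. Rochelle salt
Reagents that add atoms: none
Why: Partial reduction of γ-lactones by DIBAL-H stops at the lactol because the five-membered aluminium hemiacetal is stable at −78 °C, and the bridgehead centres are not involved.

Step 7
Reactants: 10 (1R,5R)-1,5-bis(triethylsilyloxy)-3,7-dioxabicyclo[3.3.0]octane-2,6-diol
Product: 11 (1R,5R)-1,5-bis(triethylsilyloxy)-3,7-dioxabicyclo[3.3.0]octane-2,6-diyl diacetate (anomer mixture)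
Conditions: Ac2O, pyridine, DMAP (cat.), CH2Cl2, 0 °C → rt
Reagents that add atoms: acetic anhydride, CC(=O)OC(C)=O
Why: DMAP-catalysed acylation of the lactol hydroxyls gives anomeric acetates, which are standard leaving groups for Lewis-acid generation of oxocarbenium ions.

Step 8
Reactants: 12 4-bromo-2-methoxyphenol
Product: 13 (4-bromo-2-methoxyphenoxy)(tert-butyl)dimethylsilane
Conditions: TBSCl, imidazole, DMF, rt
Reagents that add atoms: tert-butyldimethylsilyl chloride, CC(C)(C)[Si](C)(C)Cl
Why: Imidazole-promoted silylation masks the phenol for the halogen–metal exchange, and the silyl group sits para to the bromine so no silyl migration to the metalated carbon is possible.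

Step 9
Reactants: 11 (1R,5R)-1,5-bis(triethylsilyloxy)-3,7-dioxabicyclo[3.3.0]octane-2,6-diyl diacetate; 13 (4-bromo-2-methoxyphenoxy)(tert-butyl)dimethylsilane (6 equiv)
Product: 16 (1S,2R,5S,6R)-2,6-bis[4-(tert-butyldimethylsilyloxy)-3-methoxyphenyl]-1,5-bis(triethylsilyloxy)-3,7-dioxabicyclo[3.3.0]octane, via aryllithium 14 (not isolated), via diarylzinc 15 (not isolated)
Conditions: 13, n-BuLi, Et2O, −78 → −20 °C; ZnCl2 (0.5 equiv per ArLi, 1 M in Et2O), → 0 °C; then 11, BF3·OEt2 (3 equiv), CH2Cl2, −78 → −20 °C
Reagents that add atoms: n-butyllithium, CCCC[Li] (Li of 14 only); zinc chloride, Cl[Zn]Cl (Zn of 15 only)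
Why: BF3 ionises each anomeric acetate to a five-membered oxocarbenium ion that is captured by the arylzinc (Lewis-acid C-glycosylation-type arylation with an organozinc nucleophile), the aryl group entering on the convex face of the cis-fused bicycle, cis to the adjacent bridgehead silyloxy group (inside attack on the envelope, 1,2-cis to the alkoxy substituent), which should set C2 and C6 as R,R, while the position of the bromine in 13 fixes the 4-oxy-3-methoxy pattern.

Step 10
Reactants: 16 (1S,2R,5S,6R)-2,6-bis[4-(tert-butyldimethylsilyloxy)-3-methoxyphenyl]-1,5-bis(triethylsilyloxy)-3,7-dioxabicyclo[3.3.0]octane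
Product: 17 prinsepiol, (1S,2R,5S,6R)-2,6-bis(4-hydroxy-3-methoxyphenyl)-3,7-dioxabicyclo[3.3.0]octane-1,5-diol
Conditions: TBAF (6 equiv), AcOH (6 equiv), THF, 0 °C → rt
Reagents that add atoms: none
Why: Fluoride cleaves the two aryl and the two tertiary Si–O bonds in one operation, and the acetic acid buffer keeps the phenoxide from opening the para-hydroxybenzylic ethers through a quinone methide, so C2 and C6 should not epimerise.

**Compound list**

1 | L-(+)-tartaric acid, (2R,3R)-2,3-dihydroxybutanedioic acid | O[C@@H](C(=O)O)[C@@H](O)C(=O)O | starting material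
2 | dimethyl (4R,5R)-2,2-dimethyl-1,3-dioxolane-4,5-dicarboxylate | COC(=O)[C@@H]1OC(C)(C)O[C@H]1C(=O)OC | intermediate
3 | benzyl chloromethyl ether | ClCOCc1ccccc1 | starting material
4 | dimethyl (4R,5R)-4-[(benzyloxy)methyl]-2,2-dimethyl-1,3-dioxolane-4,5-dicarboxylate (trans-diester) | COC(=O)[C@]1(COCc2ccccc2)OC(C)(C)O[C@H]1C(=O)OC | intermediate (not isolated)
5 | dimethyl (4R,5R)-4,5-bis[(benzyloxy)methyl]-2,2-dimethyl-1,3-dioxolane-4,5-dicarboxylate (trans-diester) | COC(=O)[C@]1(COCc2ccccc2)OC(C)(C)O[C@@]1(COCc2ccccc2)C(=O)OC | intermediate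
6 | dimethyl (4R,5R)-4,5-bis(hydroxymethyl)-2,2-dimethyl-1,3-dioxolane-4,5-dicarboxylate | COC(=O)[C@]1(CO)OC(C)(C)O[C@@]1(CO)C(=O)OC | intermediate (not isolated)
7 | (1R,5R)-1,5-(isopropylidenedioxy)-3,7-dioxabicyclo[3.3.0]octane-2,6-dione (propellane bis-lactone acetonide) | O=C1OC[C@]2(OC(C)(C)O3)C(=O)OC[C@]123 | intermediate
8 | (1R,5R)-1,5-dihydroxy-3,7-dioxabicyclo[3.3.0]octane-2,6-dione | O=C1OC[C@]2(O)C(=O)OC[C@]12O | intermediate
9 | (1R,5R)-1,5-bis(triethylsilyloxy)-3,7-dioxabicyclo[3.3.0]octane-2,6-dione | O=C1OC[C@]2(O[Si](CC)(CC)CC)C(=O)OC[C@]12O[Si](CC)(CC)CC | intermediate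
10 | (1R,5R)-1,5-bis(triethylsilyloxy)-3,7-dioxabicyclo[3.3.0]octane-2,6-diol (anomer mixture) | OC1OC[C@]2(O[Si](CC)(CC)CC)C(O)OC[C@]12O[Si](CC)(CC)CC | intermediate
11 | (1R,5R)-1,5-bis(triethylsilyloxy)-3,7-dioxabicyclo[3.3.0]octane-2,6-diyl diacetate (anomer mixture) | CC(=O)OC1OC[C@]2(O[Si](CC)(CC)CC)C(OC(C)=O)OC[C@]12O[Si](CC)(CC)CC | intermediate
12 | 4-bromo-2-methoxyphenol | COc1cc(Br)ccc1O | starting material
13 | (4-bromo-2-methoxyphenoxy)(tert-butyl)dimethylsilane | COc1cc(Br)ccc1O[Si](C)(C)C(C)(C)C | intermediate
14 | [4-(tert-butyldimethylsilyloxy)-3-methoxyphenyl]lithium | [Li]c1ccc(O[Si](C)(C)C(C)(C)C)c(OC)c1 | intermediate (not isolated)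
15 | bis[4-(tert-butyldimethylsilyloxy)-3-methoxyphenyl]zinc | COc1cc([Zn]c2ccc(O[Si](C)(C)C(C)(C)C)c(OC)c2)ccc1O[Si](C)(C)C(C)(C)C | intermediate (not isolated)
16 | (1S,2R,5S,6R)-2,6-bis[4-(tert-butyldimethylsilyloxy)-3-methoxyphenyl]-1,5-bis(triethylsilyloxy)-3,7-dioxabicyclo[3.3.0]octane | COc1cc([C@H]2OC[C@]3(O[Si](CC)(CC)CC)[C@@H](c4ccc(O[Si](C)(C)C(C)(C)C)c(OC)c4)OC[C@]23O[Si](CC)(CC)CC)ccc1O[Si](C)(C)C(C)(C)C | intermediate
17 | prinsepiol, (1S,2R,5S,6R)-2,6-bis(4-hydroxy-3-methoxyphenyl)-3,7-dioxabicyclo[3.3.0]octane-1,5-diol | COc1cc([C@H]2OC[C@]3(O)[C@@H](c4ccc(O)c(OC)c4)OC[C@]23O)ccc1O | target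

**Step count**

Total: 10 steps. Longest linear sequence: 9 steps (steps 1–7, 9, 10 from L-tartaric acid); step 8 is the one-step side branch.

**Steps most likely to fail, with fallbacks**

Step 2. The second enolate may decompose by β-elimination or be outrun by consumption of the base by the electrophile. The second alkylation may also lose facial selectivity, and the resulting cis-diester cannot form the bis-lactone. Fallback: setting out from 2, only the first alkylation is run (LDA 1.1 equiv, 3, THF–DMPU, −78 °C) and 4 is isolated. Hydrogenolysis (H2, Pd/C, MeOH, then cat. TsOH) turns its benzyloxymethyl arm into a γ-lactone with the distal ester and should give methyl (3aR,6aR)-2,2-dimethyl-6-oxotetrahydrofuro[3,4-d][1,3]dioxole-3a(4H)-carboxylate F1. The remaining α-hydrogen now sits at the ring-fusion carbon of a cis-fused bicyclo[3.3.0] lactone. Its enolate (LDA, THF, −78 °C) is alkylated with 3 to methyl (3aR,6aR)-6a-[(benzyloxy)methyl]-2,2-dimethyl-6-oxotetrahydrofuro[3,4-d][1,3]dioxole-3a(4H)-carboxylate F2. Only the cis-fused product can form, so retention is enforced by the ring and no longer rests on the relative size of ester and CH2OBn. Hydrogenolysis of F2 with lactonisation onto the angular methyl ester comes back to the route at 7.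

Step 9. The aryl group may enter on the wrong face of the oxocarbenium ion (cis to the other ring), capture next to the quaternary carbon may be slow, or the TES ethers may be lost under BF3. Fallback: setting out from 10, aryllithium 14 (excess, made from 13 and n-BuLi as in step 9; THF, −78 → 0 °C) adds to the open hydroxy-aldehyde form of both lactols. This should give the ring-opened bis(benzylic alcohol), 1,4-bis[4-(tert-butyldimethylsilyloxy)-3-methoxyphenyl]-2,3-bis(hydroxymethyl)-2,3-bis(triethylsilyloxy)butane-1,4-diol F3, whose carbinol configuration does not matter. Acid (BF3·OEt2 or CSA, cat., CH2Cl2, −40 → 0 °C) then ionises the electron-rich benzylic alcohols, and each primary hydroxyl closes its oxolane ring on the benzylic cation (5-exo, reversible), the aryl groups taking the convex positions. The aryl–carbon bond is thus made by carbonyl addition and C2/C6 are set in the ring closure; the sequence comes back to the route at 16.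

Step 6. Reduction may run past the lactol, which would make the two arms on each carbinol identical and erase the stereochemistry. The free lactol may also undergo ring-chain isomerisation or silyl migration. Fallback: setting out from 9, DIBAL-H (CH2Cl2, −78 °C) is followed without work-up by Ac2O, pyridine and DMAP at −78 °C → rt. The bis(diisobutylaluminium) hemiacetal F4 is acetylated in the flask (reductive acetylation of lactones), so that neither a free lactol nor an open aldehyde is ever present, and the route is rejoined at 11.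

**Further compounds**

F1 | step 2 | methyl (3aR,6aR)-2,2-dimethyl-6-oxotetrahydrofuro[3,4-d][1,3]dioxole-3a(4H)-carboxylate | COC(=O)[C@@]12COC(=O)[C@@H]1OC(C)(C)O2
F2 | step 2 | methyl (3aR,6aR)-6a-[(benzyloxy)methyl]-2,2-dimethyl-6-oxotetrahydrofuro[3,4-d][1,3]dioxole-3a(4H)-carboxylate | COC(=O)[C@@]12COC(=O)[C@]1(COCc3ccccc3)OC(C)(C)O2
F3 | step 9 | 1,4-bis[4-(tert-butyldimethylsilyloxy)-3-methoxyphenyl]-2,3-bis(hydroxymethyl)-2,3-bis(triethylsilyloxy)butane-1,4-diol (carbinol epimers) | COc1cc(C(O)[C@](CO)(O[Si](CC)(CC)CC)[C@@](CO)(O[Si](CC)(CC)CC)C(O)c2ccc(O[Si](C)(C)C(C)(C)C)c(OC)c2)ccc1O[Si](C)(C)C(C)(C)C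
F4 | step 6 | (1R,5R)-2,6-bis(diisobutylaluminiooxy)-1,5-bis(triethylsilyloxy)-3,7-dioxabicyclo[3.3.0]octane | CC(C)C[Al](CC(C)C)OC1OC[C@]2(O[Si](CC)(CC)CC)C(O[Al](CC(C)C)CC(C)C)OC[C@]12O[Si](CC)(CC)CC
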